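The target is fisetinidol-(4α→6)-mollisacacidin, the dimer of (+)-mollisacacidin, so one monomer supplies both units and the C4–C6 bond is formed last by acid-mediated self-condensation. Everything rests on how the monomer's pyran ring (O1, C2, C3, C4, C4a, C8a; ring C of each unit) is made: O1–C2(aryl)–C3(OH) is the imprint of a trans aryl epoxide opened by the ring A phenol, and C3–C4(=O) that of an aryl glyoxal. The key step inserts C2, as a chiral sulfonium benzylide, between O1 and the hemiacetal carbon of a five-membered 2-hydroxybenzofuran-3(2H)-one, expanding it to the (2R,3R)-dihydroflavonol and setting C2 and C3 in one operation.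

Key step: step 5

Remark 1: the (2-hydroxyaryl)glyoxal is taken to rest as its cyclic hemiacetal, the 2-hydroxybenzofuran-3(2H)-one, which reopens to the glyoxal phenoxide on deprotonation.
Remark 2: the benzylide of (2R,5R)-2,5-dimethylthiolane is assumed to attack aldehydes so that the benzylic epoxide carbon becomes S; should the sense be opposite, the enantiomeric sulfide from (2R,5R)-hexane-2,5-diol is used in the same way.

Step 1
Reactants: 1 (2S,5S)-hexane-2,5-diol
Product: 2 (2S,5S)-hexane-2,5-diyl dimethanesulfonate
Conditions: MsCl, Et3N, CH2Cl2, 0 °C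
Reagents that add atoms: methanesulfonyl chloride, CS(=O)(=O)Cl
Why: Mesylation takes place at oxygen, so both carbinol configurations are retained.

Step 2
Reactants: 2 (2S,5S)-hexane-2,5-diyl dimethanesulfonate
Product: 3 (2R,5R)-2,5-dimethylthiolane
Conditions: Na2S·9H2O, DMSO, rt → 50 °C; distillation
Reagents that add atoms: sodium sulfide, [Na+].[Na+].[S-2]
Why: Double SN2 thioetherification (intermolecular, then 5-exo-tet) inverts both centres and should turn the (2S,5S) dimesylate into the trans (2R,5R) thiolane.

Step 3
Reactants: 3 (2R,5R)-2,5-dimethylthiolane; 4 3,4-bis(benzyloxy)benzyl chloride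
Product: 5 (2R,5R)-1-[3,4-bis(benzyloxy)benzyl]-2,5-dimethylthiolan-1-ium tetrafluoroborate
Conditions: AgBF4, acetone, rt, dark
Reagents that add atoms: silver tetrafluoroborate, [Ag+].F[B-](F)(F)F
Why: S-alkylation of the dialkyl sulfide by the electron-rich benzylic chloride is driven by precipitation of AgCl, and the twofold symmetry of the sulfide makes both sulfur faces equivalent, so a single sulfonium salt should form.

Step 4
Reactants: 6 4'-(benzyloxy)-2'-hydroxyacetophenone
Product: 7 6-(benzyloxy)-2-hydroxybenzofuran-3(2H)-one (racemic at the hemiacetal carbon)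
Conditions: SeO2, 1,4-dioxane/H2O, reflux; azeotropic drying (toluene)
Reagents that add atoms: selenium dioxide, O=[Se]=O
Why: Riley oxidation converts the acetyl methyl into the glyoxal aldehyde, onto which the ortho phenol adds (5-exo-trig) to give the five-membered cyclic hemiacetal.

Step 5
Reactants: 5 (2R,5R)-1-[3,4-bis(benzyloxy)benzyl]-2,5-dimethylthiolan-1-ium tetrafluoroborate; 7 6-(benzyloxy)-2-hydroxybenzofuran-3(2H)-one
Product: 11 (2R,3R)-7-(benzyloxy)-2-[3,4-bis(benzyloxy)phenyl]-3-hydroxychroman-4-one (tri-O-benzylfustin), via glyoxal phenoxide 8 (not isolated), via sulfonium ylide 9 (not isolated), via trans-epoxy ketone 10 (not isolated)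
Conditions: 5, KN(SiMe3)2, THF/CH2Cl2, −78 °C; then potassium salt of 7 (KN(SiMe3)2, THF), −78 → 0 °C; AcOH, 0 °C
Reagents that add atoms: none
Why: Deprotonation opens hemiacetal 7 to the phenoxide of glyoxal 8, whose aldehyde is attacked by ylide 9; collapse of the anti betaine (3-exo-tet) gives trans-epoxy ketone 10 with loss of the sulfide, and the ortho phenoxide O1 then opens the epoxide at the benzylic carbon (6-endo-tet, inversion), so the ylide carbon becomes C2 between O1 and the former hemiacetal carbon C3 and the five-membered ring recloses one atom larger as ring C. The closest known reaction types are the asymmetric Corey–Chaykovsky epoxidation of aldehydes with chiral sulfonium benzylides, including lactols and hemiaminals that react through their open form and re-close onto the epoxide, and the closure of 2'-hydroxychalcone epoxides to dihydroflavonols in the Algar–Flynn–Oyamada reaction. C2 is set by the twofold-symmetric sulfide, which shields one face of the ylide carbon (reagent control: S in 10, R after inversion); C3 follows from the trans epoxide and, lying α to the C4 ketone, can relax to the trans (3R) isomer should any cis material form. The aldehyde is preferred over the aryl ketone because the ketone is deactivated by the ortho and para oxygen donors; 6-endo is preferred over 5-exo opening because the benzylic terminus is electron-rich and C5 carries no substituent. A cold acetic acid quench limits base-induced opening of ring C.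

Step 6
Reactants: 11 (2R,3R)-7-(benzyloxy)-2-[3,4-bis(benzyloxy)phenyl]-3-hydroxychroman-4-one
Product: 12 (+)-fustin [(2R,3R)-2-(3,4-dihydroxyphenyl)-3,7-dihydroxychroman-4-one]
Conditions: H2 (1 atm), 10% Pd/C, EtOAc/MeOH, rt; recrystallisation to raise enantiomeric purity
Reagents that add atoms: none
Why: Hydrogenolysis removes the three aryl benzyl ethers, while the C4 aryl ketone and the C2–O1 bond should persist at 1 atm and rt and C2 and C3 are untouched.

Step 7
Reactants: 12 (+)-fustin
Product: 13 (+)-mollisacacidin [(2R,3S,4R)-2-(3,4-dihydroxyphenyl)chromane-3,4,7-triol]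
Conditions: NaBH4, EtOH, 0 °C → rt; AcOH to pH 6
Reagents that add atoms: none
Why: Borohydride reduction of the chroman-4-one by axial hydride delivery to the half-chair with equatorial 2-aryl and 3-hydroxyl should set C4 as R (equatorial OH, 3,4-trans); the change of descriptor at C3 from R to S is only a change of priorities.

Step 8
Reactants: 13 (+)-mollisacacidin (two molecules)
Product: 15 fisetinidol-(4α→6)-mollisacacidin (target), via flavan-4-yl cation 14 (not isolated)
Conditions: 0.1 M aq HCl, N2, rt → 40 °C, concentrated solution, stopped at partial conversion; Sephadex LH-20 (EtOH), recovered 13 recycled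
Reagents that add atoms: none
Why: Acid ionises the C4 hydroxyl of one molecule of 13 to the benzylic cation 14 (stabilised by O1 and the para 7-hydroxyl), which is captured in a Friedel–Crafts alkylation by C6 of a second molecule (ortho to its 7-hydroxyl, para to its O1, less hindered than C8) from the face anti to the C3 hydroxyl, which should set C4 of the upper unit as R (3,4-trans) while the lower unit keeps its own C4 hydroxyl.

Compound list
1 | (2S,5S)-hexane-2,5-diol | C[C@H](O)CC[C@H](C)O | starting material
2 | (2S,5S)-hexane-2,5-diyl dimethanesulfonate | C[C@H](OS(C)(=O)=O)CC[C@H](C)OS(C)(=O)=O | intermediate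
3 | (2R,5R)-2,5-dimethylthiolane | C[C@@H]1CC[C@@H](C)S1 | intermediate
4 | 3,4-bis(benzyloxy)benzyl chloride | ClCc1ccc(OCc2ccccc2)c(OCc2ccccc2)c1 | starting material
5 | (2R,5R)-1-[3,4-bis(benzyloxy)benzyl]-2,5-dimethylthiolan-1-ium tetrafluoroborate | C[C@@H]1CC[C@@H](C)[S+]1Cc1ccc(OCc2ccccc2)c(OCc2ccccc2)c1.F[B-](F)(F)F | intermediate
6 | 4'-(benzyloxy)-2'-hydroxyacetophenone | CC(=O)c1ccc(OCc2ccccc2)cc1O | starting material
7 | 6-(benzyloxy)-2-hydroxybenzofuran-3(2H)-one (racemic hemiacetal) | O=C1c2ccc(OCc3ccccc3)cc2OC1O | intermediate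
8 | 2-[4-(benzyloxy)-2-hydroxyphenyl]-2-oxoacetaldehyde (open form of 7, present as its potassium phenoxide; not isolated) | O=CC(=O)c1ccc(OCc2ccccc2)cc1O | intermediate
9 | (2R,5R)-2,5-dimethylthiolan-1-ium 3,4-bis(benzyloxy)benzylide (not isolated) | C[C@@H]1CC[C@@H](C)[S+]1[CH-]c1ccc(OCc2ccccc2)c(OCc2ccccc2)c1 | intermediate
10 | [(2R,3S)-3-[3,4-bis(benzyloxy)phenyl]oxiran-2-yl][4-(benzyloxy)-2-hydroxyphenyl]methanone (trans; not isolated) | O=C(c1ccc(OCc2ccccc2)cc1O)[C@@H]1O[C@H]1c1ccc(OCc2ccccc2)c(OCc2ccccc2)c1 | intermediate
11 | (2R,3R)-7-(benzyloxy)-2-[3,4-bis(benzyloxy)phenyl]-3-hydroxychroman-4-one (tri-O-benzylfustin; 2,3-trans) | O=C1c2ccc(OCc3ccccc3)cc2O[C@H](c2ccc(OCc3ccccc3)c(OCc3ccccc3)c2)[C@H]1O | intermediate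
12 | (+)-fustin, (2R,3R)-2-(3,4-dihydroxyphenyl)-3,7-dihydroxychroman-4-one | O=C1c2ccc(O)cc2O[C@H](c2ccc(O)c(O)c2)[C@H]1O | intermediate
13 | (+)-mollisacacidin, (2R,3S,4R)-2-(3,4-dihydroxyphenyl)chromane-3,4,7-triol (2,3-trans-3,4-trans) | Oc1ccc2c(c1)O[C@H](c1ccc(O)c(O)c1)[C@@H](O)[C@@H]2O | intermediate
14 | (2R,3S)-2-(3,4-dihydroxyphenyl)-3,7-dihydroxychroman-4-ylium (C4 cation of 13; not isolated) | Oc1ccc2c(c1)O[C@H](c1ccc(O)c(O)c1)[C@@H](O)[CH+]2 | intermediate
15 | (2R,3S,4R)-2-(3,4-dihydroxyphenyl)-6-[(2R,3S,4R)-2-(3,4-dihydroxyphenyl)-3,7-dihydroxychroman-4-yl]chromane-3,4,7-triol | Oc1ccc2c(c1)O[C@H](c1ccc(O)c(O)c1)[C@@H](O)[C@@H]2c1cc2c(cc1O)O[C@H](c1ccc(O)c(O)c1)[C@@H](O)[C@@H]2O | target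

Total step count: 8
Longest linear sequence: 7 steps (steps 1, 2, 3, 5, 6, 7, 8)

Steps most likely to fail

Step 5. What may go wrong is poor facial selectivity at the ylide carbon, so that 11 forms with low enantiomeric purity; betaine formation with the very electrophilic glyoxal may be partly irreversible, which would worsen this. The fallback keeps the ring expansion but gives up asymmetric induction and separates the enantiomers afterwards. It sets out from 4 and 7. S-alkylation of tetrahydrothiophene with 4 (AgBF4, acetone) should give 1-[3,4-bis(benzyloxy)benzyl]thiolan-1-ium tetrafluoroborate F1. Its ylide (KN(SiMe3)2, −78 °C) and the potassium salt of 7 should give, by the same epoxide-forming ring expansion, racemic trans-7-(benzyloxy)-2-[3,4-bis(benzyloxy)phenyl]-3-hydroxychroman-4-one F2. Preparative chromatography on an amylose tris(3,5-dimethylphenylcarbamate) phase then returns the (2R,3R) enantiomer, and the route is rejoined at 11.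

Step 8. What may go wrong is uncontrolled chain growth, since the dimer is itself both electrophile and nucleophile, together with scrambling between 4α and 4β attack and between C6 and C8 attack. The fallback separates the roles of electrophile and nucleophile. It sets out from 13. Part of 13 is treated with phenylmethanethiol in acetic acid, which through the same C4 cation should give (2R,3R)-4-(benzylsulfanyl)-2-(3,4-dihydroxyphenyl)chromane-3,7-diol F3 (either C4 epimer serves). Activation of F3 with AgBF4 in THF at 0 °C in the presence of a four- to fivefold excess of 13 should ionise only the thioether, because the C4 hydroxyl of 13 and of the product is inert to the thiophilic silver salt. Capture by C6 of 13 rejoins the route at 15, and excess 13 is recovered.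

Step 4. What may go wrong is over-oxidation of the glyoxal to the arylglyoxylic acid and oligomerisation of its hydrate, so that no clean hemiacetal is obtained. The fallback builds the five-membered ring first and hydroxylates it afterwards. It sets out from 6. α-Bromination (CuBr2, EtOAc/CHCl3, reflux) should give 2-bromo-1-[4-(benzyloxy)-2-hydroxyphenyl]ethan-1-one F4. Intramolecular O-alkylation (NaOAc, EtOH, reflux) should close it to 6-(benzyloxy)benzofuran-3(2H)-one F5. Silylation (TBSOTf, Et3N, CH2Cl2) should give {[6-(benzyloxy)benzofuran-3-yl]oxy}(tert-butyl)dimethylsilane F6. Rubottom oxidation of F6 (dimethyldioxirane, acetone, −40 °C; then dilute HCl, THF) rejoins the route at 7.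

Further compounds
F1 | step 5 | 1-[3,4-bis(benzyloxy)benzyl]thiolan-1-ium tetrafluoroborate | C1CC[S+](C1)Cc1ccc(OCc2ccccc2)c(OCc2ccccc2)c1.F[B-](F)(F)F
F2 | step 5 | racemic trans-7-(benzyloxy)-2-[3,4-bis(benzyloxy)phenyl]-3-hydroxychroman-4-one | O=C1c2ccc(OCc3ccccc3)cc2OC(c2ccc(OCc3ccccc3)c(OCc3ccccc3)c2)C1O
F3 | step 8 | (2R,3R)-4-(benzylsulfanyl)-2-(3,4-dihydroxyphenyl)chromane-3,7-diol (C4 epimers) | Oc1ccc2c(c1)O[C@H](c1ccc(O)c(O)c1)[C@@H](O)C2SCc1ccccc1
F4 | step 4 | 2-bromo-1-[4-(benzyloxy)-2-hydroxyphenyl]ethan-1-one | O=C(CBr)c1ccc(OCc2ccccc2)cc1O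
F5 | step 4 | 6-(benzyloxy)benzofuran-3(2H)-one | O=C1COc2cc(OCc3ccccc3)ccc12
F6 | step 4 | {[6-(benzyloxy)benzofuran-3-yl]oxy}(tert-butyl)dimethylsilane | CC(C)(C)[Si](C)(C)Oc1coc2cc(OCc3ccccc3)ccc12
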